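Remark on the chemistry (assumption): atom labels C1–C8 follow the 3,7-dioxabicyclo[3.3.0]octane numbering. C1 is the carbinol bridgehead, C2 the CH that bears the 4-hydroxy-3-methoxyphenyl group, then O3, C4, C5 (the CH bridgehead), C6 (the CH that bears the 3,4-dimethoxyphenyl group), O7 and C8. Ring A is C1–C2–O3–C4–C5 and ring B is C1–C5–C6–O7–C8. The palladium/indium propargylation is taken to run with overall inversion at the propargylic carbon (anti SN2' oxidative addition, retentive transmetalation, syn SE2' addition).

## Analysis of the target

The target 18 is a 2,6-diaryl-3,7-dioxabicyclo[3.3.0]octan-1-ol, an 8-hydroxylated furofuran lignan. Its two oxolane rings, ring A and ring B, are cis-fused along the C1–C5 bond. The four contiguous stereocentres are (1S,2R,5R,6S): the C1 hydroxyl and H5 are cis, and both aryl groups lie on the convex face, the C2 aryl cis to the C1 hydroxyl and the C6 aryl cis to H5. The two halves are not equivalent. The guaiacyl ring with the free phenol sits on C2 next to the carbinol, and the veratryl ring sits on C6 next to the CH bridgehead, so no dimerisation or symmetry can be used and C1 must be told apart from C5. The sensitive groups are the free phenol (oxidation, and quinone-methide-type opening of ring A at C2), the benzylic ether carbons C2 and C6 (ionisation and epimerisation in acid, hydrogenolysis), the tertiary β-alkoxy alcohol at C1 (dehydration or semipinacol shift in acid) and two electron-rich arenes. The feature that invites the key move is the C1–C2 bond of ring A. It joins the oxygen-bearing bridgehead C1 to the oxygen-bearing benzylic carbon C2, two carbons of like (acceptor) polarity in a pinacol-type 1,2-dioxygen pattern that no ionic aldol-type union delivers directly. The hard part is the fully substituted carbinol at the ring fusion, flanked by three stereocentres, which has to be made with the C2 aryl exo and in one enantiomer.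

## Retrosynthetic reasoning

18 ⇒ 17. The phenol is unmasked last. It is carried as the silyl ether 17 because a free phenol would quench an excited ketone and would disturb the organometallic step. Fluoride cleavage does not touch the acid-labile benzylic ethers.

17 ⇒ 15 (through biradical 16). The C1–C2 bond is cut. This is the one bond between two oxygenated carbons, and cutting it removes ring A, the tertiary carbinol and the C2 stereocentre together. What remains is the monocyclic ketone 15 with only C5 and C6 as stereocentres. The forward reaction is a Norrish–Yang photocyclisation. The excited C1 carbonyl takes a hydrogen from the benzylic ether carbon C2, and biradical 16 must then close to the cis-fused bicycle with the aryl group exo. The O3–C4 tether on C5 should enforce the fusion and relay the configuration of C5 to C1 and C2.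

15 ⇒ 13 (through gold carbene 14). The O7–C8 bond and the carbonyl oxygen are removed. The terminal alkyne of 13 serves as a masked α-oxo carbene: a gold-catalysed oxidation with an amine N-oxide followed by O–H insertion of the C6 hydroxyl. This makes ring B and the ketone in one neutral step. It avoids a diazoketone and any base that could epimerise C5 or open ring B by β-elimination. The anti relationship in 13 becomes the trans relationship in 15.

13 ⇒ 10 + 11 (through allenylindium 12). The C5–C6 bond is cut. A Marshall propargylation joins mesylate 10 and aldehyde 11 and sets C5 and C6 in one event from the single stereocentre of 10: C5 by chirality transfer through the allene axis of 12, C6 by the cyclic transition state. The benzyl-type ether that will later deliver C2 is already in place, so no protecting group is spent on O3.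

10 ⇒ 9 ⇒ 7 + 4. The mesylate comes from alcohol 9. The ether bond O3–C2 of 9 is cut to diol 7 and bromide 4, and is formed through stannylene acetal 8, which directs alkylation to the primary oxygen.

7 ⇒ 6 ⇒ 5. Diol 7 is traced through alkyne 6 to the chiral-pool aldehyde 5 by a one-carbon alkyne homologation. This is the one bought stereocentre, from which all four stereocentres of 18 are relayed.

4 ⇒ 3 ⇒ 2 ⇒ 1. Bromide 4 comes from vanillin 1 by silylation, reduction and bromination.

## Alternatives that were turned down

Alternative 1: the textbook disconnection cuts both benzylic C–O bonds (C2–O3 and C6–O7) and leads to the open-chain pentaol A1. The forward key step is an acid-mediated double cyclodehydration through benzylic cations. It was turned down for three reasons. The key step forms no C–C bond and sets the benzylic centres only by thermodynamic preference. The C2 cation sits next to the tertiary carbinol C1, so a semipinacol shift or dehydration competes with ring closure, and five hydroxyls allow wrong ring pairings. A1 itself must be built with C1 and C5 defined, by two aldol additions, an α-hydroxylation and exhaustive reduction, which is longer than the whole chosen route and leaves the key step little to do.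

Alternative 2: the C1–O bond is cut last, on a bicycle that carries a lactone carbonyl at C8 to mark C1. The enolate of lactone A2 would be oxygenated with a sulfonyloxaziridine from the convex face to give hydroxy lactone A3, and the C8 carbonyl would then be reduced to the methylene. It was turned down because the key step sets one stereocentre only, on a skeleton whose three other stereocentres and both rings must already be in place. After it, the lactone still has to be taken down to the ether in two redox steps, in the presence of a tertiary alcohol and two benzylic ethers that ionise under the Lewis-acid/silane conditions normally used. The enantioselective construction of A2 would cost about as many steps as the chosen route needs in total.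

Alternative 3: a radical cascade would cut C1–C5 and C6–O7 and start from the open-chain keto ether A4. A ketyl radical at C1 (for example from SmI2) would close ring A by 5-exo addition to the cinnamyl double bond. The benzylic radical at C6 would then have to be oxidised and trapped by the C8 hydroxyl to close ring B. It was turned down on mechanism. The reductant that makes the ketyl also reduces the benzylic radical to an organometallic that is protonated, so ring B would not close without a separate benzylic oxidation. The only stereocentre of A4, C2, lies between an aryl group and a ketone and would racemise by enolisation. C5 and C6 would be set only by modest 1,2-induction in the radical closure.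

Key step: step 10

## Route

Step 1
Reactants: 1 vanillin (4-hydroxy-3-methoxybenzaldehyde)
Product: 2 4-[(tert-butyldimethylsilyl)oxy]-3-methoxybenzaldehyde
Conditions: TBSCl, imidazole, DMF, rt
Reagents that add atoms: tert-butyldimethylsilyl chloride (TBSCl), CC(C)(C)[Si](C)(C)Cl
Why: Standard silylation of a phenol; the silyl ether masks the only acidic and oxidisable OH, which would quench the excited ketone in step 10, and it can be removed at the end with fluoride without acid.

Step 2
Reactants: 2 4-[(tert-butyldimethylsilyl)oxy]-3-methoxybenzaldehyde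
Product: 3 {4-[(tert-butyldimethylsilyl)oxy]-3-methoxyphenyl}methanol
Conditions: NaBH4, MeOH, 0 °C
Reagents that add atoms: none
Why: Borohydride reduction of an aromatic aldehyde; at 0 °C and short reaction time the aryl silyl ether should survive.

Step 3
Reactants: 3 {4-[(tert-butyldimethylsilyl)oxy]-3-methoxyphenyl}methanol
Product: 4 [4-(bromomethyl)-2-methoxyphenoxy](tert-butyl)dimethylsilane
Conditions: CBr4, PPh3, CH2Cl2, 0 °C
Reagents that add atoms: carbon tetrabromide, BrC(Br)(Br)Br
Why: Appel bromination under neutral conditions, which spares the aryl silyl ether; the electron-rich benzylic bromide is used at once in step 6.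

Step 4
Reactants: 5 (R)-2,2-dimethyl-1,3-dioxolane-4-carbaldehyde
Product: 6 (S)-4-ethynyl-2,2-dimethyl-1,3-dioxolane
Conditions: dimethyl (1-diazo-2-oxopropyl)phosphonate, K2CO3, MeOH, 0 °C to rt
Reagents that add atoms: dimethyl (1-diazo-2-oxopropyl)phosphonate, COP(=O)(OC)C(=[N+]=[N-])C(C)=O
Why: Ohira–Bestmann homologation turns the aldehyde into the terminal alkyne under mild carbonate conditions that should not epimerise the α-alkoxy aldehyde; the stereocentre is not touched, and the descriptor changes from R to S only because the priorities change.

Step 5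
Reactants: 6 (S)-4-ethynyl-2,2-dimethyl-1,3-dioxolane
Product: 7 (S)-but-3-yne-1,2-diol
Conditions: Amberlyst 15 (H+ resin), MeOH–H2O, rt
Reagents that add atoms: none
Why: Acid-catalysed hydrolysis of the acetonide; the resin is filtered off, so the water-soluble diol is obtained by evaporation without extraction.

Step 6
Reactants: 7 (S)-but-3-yne-1,2-diol and 4 [4-(bromomethyl)-2-methoxyphenoxy](tert-butyl)dimethylsilane
Product: 9 (S)-1-({4-[(tert-butyldimethylsilyl)oxy]-3-methoxyphenyl}methoxy)but-3-yn-2-ol, via stannylene acetal 8 (not isolated)
Conditions: Bu2SnO, toluene, reflux (Dean–Stark); then 4, Bu4NI, toluene, 70 °C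
Reagents that add atoms: none
Why: Stannylene-acetal alkylation of a terminal 1,2-diol goes to the primary oxygen, whereas a Williamson reaction would favour the more acidic propargylic hydroxyl; the fluoride-free iodide activation spares the aryl silyl ether, and the stereocentre is not involved.

Step 7
Reactants: 9 (S)-1-({4-[(tert-butyldimethylsilyl)oxy]-3-methoxyphenyl}methoxy)but-3-yn-2-ol
Product: 10 (S)-1-({4-[(tert-butyldimethylsilyl)oxy]-3-methoxyphenyl}methoxy)but-3-yn-2-yl methanesulfonate
Conditions: MsCl, Et3N, CH2Cl2, −40 °C
Reagents that add atoms: methanesulfonyl chloride, CS(=O)(=O)Cl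
Why: Mesylation of the secondary propargylic alcohol forms an O–S bond, so the configuration is retained.

Step 8
Reactants: 10 (S)-1-({4-[(tert-butyldimethylsilyl)oxy]-3-methoxyphenyl}methoxy)but-3-yn-2-yl methanesulfonate and 11 3,4-dimethoxybenzaldehyde (veratraldehyde)
Product: 13 (1S,2R)-1-(3,4-dimethoxyphenyl)-2-[({4-[(tert-butyldimethylsilyl)oxy]-3-methoxyphenyl}methoxy)methyl]but-3-yn-1-ol, via allenylindium 12 (not isolated)
Conditions: Pd(dppf)Cl2 (5 mol %), InI (1.3 equiv), THF–HMPA (3:1), rt
Reagents that add atoms: none
Why: Marshall propargylation: zerovalent palladium adds to 10 in an anti SN2' sense, and transmetalation to indium with retention gives the (aS)-allenylindium 12, which adds to the aldehyde syn to indium through a cyclic six-membered SE2' transition state. The net inversion at the propargylic carbon sets C5 (R), and the chair-like transition state with the aryl group equatorial sets C6 (S), which is the anti adduct. The syn adduct, epimeric at C6, should be removable by chromatography at this stage.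

Step 9
Reactants: 13 (1S,2R)-1-(3,4-dimethoxyphenyl)-2-[({4-[(tert-butyldimethylsilyl)oxy]-3-methoxyphenyl}methoxy)methyl]but-3-yn-1-ol
Product: 15 (4R,5S)-5-(3,4-dimethoxyphenyl)-4-[({4-[(tert-butyldimethylsilyl)oxy]-3-methoxyphenyl}methoxy)methyl]oxolan-3-one, via α-oxo gold carbene 14 (not isolated)
Conditions: Ph3PAuNTf2 (5 mol %), 8-methylquinoline N-oxide (1.5 equiv), ClCH2CH2Cl, rt
Reagents that add atoms: 8-methylquinoline N-oxide, Cc1cccc2ccc[n+]([O-])c12
Why: Gold-catalysed oxidative cyclisation of a homopropargylic alcohol: the N-oxide adds to the gold-bound terminal alkyne at the internal carbon, N–O cleavage gives the α-oxo gold carbene 14, and O–H insertion of the C6 hydroxyl closes ring B through the O7–C8 bond. The acid-free, room-temperature conditions should leave C5 (now α to the ketone) and the benzylic C6 untouched, so the anti adduct gives the trans-4,5-disubstituted oxolan-3-one.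

Step 10
Reactants: 15 (4R,5S)-5-(3,4-dimethoxyphenyl)-4-[({4-[(tert-butyldimethylsilyl)oxy]-3-methoxyphenyl}methoxy)methyl]oxolan-3-one
Product: 17 (1S,2R,5R,6S)-2-{4-[(tert-butyldimethylsilyl)oxy]-3-methoxyphenyl}-6-(3,4-dimethoxyphenyl)-3,7-dioxabicyclo[3.3.0]octan-1-ol, via 1,5-biradical 16 (not isolated)
Conditions: hν (medium-pressure Hg lamp, Pyrex filter, λ > 300 nm), degassed benzene (0.01 M), rt
Reagents that add atoms: none
Why: Norrish–Yang photocyclisation of a β-alkoxy ketone: n,π* excitation of the C1 carbonyl is followed by abstraction of a δ-hydrogen from the benzylic ether carbon C2 through a seven-membered transition state, giving the 1,5-biradical 16 (hydroxy radical at C1, α-alkoxybenzyl radical at C2), which recombines to form the C1–C2 bond. The closest known reaction type is the photocyclisation of β-alkoxy ketones to oxolan-3-ols, which has been applied to 4-(benzyloxymethyl)oxolan-3-ones to give 2-aryl-3,7-dioxabicyclo[3.3.0]octan-1-ols. Ring A is closed by radical–radical recombination to a five-membered ring, and because the O3–C4 tether is anchored on C5 only the cis-fused bicycle can form. C1 is therefore controlled by C5: C2 is delivered to the face of C1 that is syn to C4, which leaves the new hydroxyl cis to H5. C2 is controlled in the closure: the planar benzylic radical should turn its aryl group to the convex face (cis to the C1 hydroxyl), away from C8H2 and ring B on the concave face, while the C6 aryl group, trans to the tether, stays out of the way. The step needs hydrogen abstraction at C2 to beat α-cleavage of the α-alkoxy ketone; the substrate has no reachable γ-hydrogen (the γ-atoms are O3 and O7, and H6 is held in ring B away from the carbonyl oxygen), and the C2–H bond is weakened by both the aryl group and O3. The silyl ether keeps the phenol from quenching the excited ketone by hydrogen transfer, and Pyrex-filtered light excites the ketone rather than the arenes.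

Step 11
Reactants: 17 (1S,2R,5R,6S)-2-{4-[(tert-butyldimethylsilyl)oxy]-3-methoxyphenyl}-6-(3,4-dimethoxyphenyl)-3,7-dioxabicyclo[3.3.0]octan-1-ol
Product: 18 (1S,2R,5R,6S)-6-(3,4-dimethoxyphenyl)-2-(4-hydroxy-3-methoxyphenyl)-3,7-dioxabicyclo[3.3.0]octan-1-ol
Conditions: Bu4NF, AcOH (1:1), THF, 0 °C
Reagents that add atoms: none
Why: Fluoride cleavage of the aryl silyl ether; the acetic acid buffer protonates the phenoxide at once, so that it cannot expel O3 from the para benzylic carbon C2 and epimerise it, and no stereocentre is touched.

## Compound list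

1 | vanillin (4-hydroxy-3-methoxybenzaldehyde) | COc1cc(C=O)ccc1O | starting material
2 | 4-[(tert-butyldimethylsilyl)oxy]-3-methoxybenzaldehyde | COc1cc(C=O)ccc1O[Si](C)(C)C(C)(C)C | intermediate
3 | {4-[(tert-butyldimethylsilyl)oxy]-3-methoxyphenyl}methanol | COc1cc(CO)ccc1O[Si](C)(C)C(C)(C)C | intermediate
4 | [4-(bromomethyl)-2-methoxyphenoxy](tert-butyl)dimethylsilane | COc1cc(CBr)ccc1O[Si](C)(C)C(C)(C)C | intermediate
5 | (R)-2,2-dimethyl-1,3-dioxolane-4-carbaldehyde | O=C[C@H]1COC(C)(C)O1 | starting material
6 | (S)-4-ethynyl-2,2-dimethyl-1,3-dioxolane | C#C[C@H]1COC(C)(C)O1 | intermediate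
7 | (S)-but-3-yne-1,2-diol | C#C[C@H](O)CO | intermediate
8 | (S)-2,2-dibutyl-4-ethynyl-1,3,2-dioxastannolane (stannylene acetal, not isolated) | C#C[C@H]1CO[Sn](CCCC)(CCCC)O1 | intermediate
9 | (S)-1-({4-[(tert-butyldimethylsilyl)oxy]-3-methoxyphenyl}methoxy)but-3-yn-2-ol | C#C[C@H](O)COCc1ccc(O[Si](C)(C)C(C)(C)C)c(OC)c1 | intermediate
10 | (S)-1-({4-[(tert-butyldimethylsilyl)oxy]-3-methoxyphenyl}methoxy)but-3-yn-2-yl methanesulfonate | C#C[C@H](OS(C)(=O)=O)COCc1ccc(O[Si](C)(C)C(C)(C)C)c(OC)c1 | intermediate
11 | 3,4-dimethoxybenzaldehyde (veratraldehyde) | COc1ccc(C=O)cc1OC | starting material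
12 | (aS)-[4-({4-[(tert-butyldimethylsilyl)oxy]-3-methoxyphenyl}methoxy)buta-1,2-dien-1-yl]indium iodide methanesulfonate (allenylindium, not isolated) | CS(=O)(=O)O[In](I)[CH]=[C@@]=[CH]COCc1ccc(O[Si](C)(C)C(C)(C)C)c(OC)c1 | intermediate
13 | (1S,2R)-1-(3,4-dimethoxyphenyl)-2-[({4-[(tert-butyldimethylsilyl)oxy]-3-methoxyphenyl}methoxy)methyl]but-3-yn-1-ol | C#C[C@H](COCc1ccc(O[Si](C)(C)C(C)(C)C)c(OC)c1)[C@H](O)c1ccc(OC)c(OC)c1 | intermediate
14 | [(3R,4S)-4-(3,4-dimethoxyphenyl)-4-hydroxy-3-[({4-[(tert-butyldimethylsilyl)oxy]-3-methoxyphenyl}methoxy)methyl]-2-oxobutylidene](triphenylphosphine)gold cation (α-oxo gold carbene, not isolated) | O=C(C=[Au][P+](c1ccccc1)(c1ccccc1)c1ccccc1)[C@H](COCc1ccc(O[Si](C)(C)C(C)(C)C)c(OC)c1)[C@H](O)c1ccc(OC)c(OC)c1 | intermediate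
15 | (4R,5S)-5-(3,4-dimethoxyphenyl)-4-[({4-[(tert-butyldimethylsilyl)oxy]-3-methoxyphenyl}methoxy)methyl]oxolan-3-one | COc1cc(COC[C@@H]2[C@@H](c3ccc(OC)c(OC)c3)OCC2=O)ccc1O[Si](C)(C)C(C)(C)C | intermediate
16 | 1,5-biradical from 15 (hydroxy radical at C1, α-alkoxybenzyl radical at C2; C5 and C6 as in 15; not isolated) | COc1cc([CH]OC[C@@H]2[C@@H](c3ccc(OC)c(OC)c3)OC[C]2O)ccc1O[Si](C)(C)C(C)(C)C | intermediate
17 | (1S,2R,5R,6S)-2-{4-[(tert-butyldimethylsilyl)oxy]-3-methoxyphenyl}-6-(3,4-dimethoxyphenyl)-3,7-dioxabicyclo[3.3.0]octan-1-ol | COc1cc([C@H]2OC[C@@H]3[C@@H](c4ccc(OC)c(OC)c4)OC[C@]23O)ccc1O[Si](C)(C)C(C)(C)C | intermediate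
18 | (1S,2R,5R,6S)-6-(3,4-dimethoxyphenyl)-2-(4-hydroxy-3-methoxyphenyl)-3,7-dioxabicyclo[3.3.0]octan-1-ol (CNP0141816.1) | COc1cc([C@H]2OC[C@@H]3[C@@H](c4ccc(OC)c(OC)c4)OC[C@]23O)ccc1O | target

## Step count and least certain steps

Total step count: 11. Longest linear sequence: 9 steps (steps 1, 2, 3, 6, 7, 8, 9, 10, 11, from vanillin 1); the branch from 5 (steps 4 and 5) joins at step 6.

Step 10 (key step). What may go wrong: α-cleavage of the excited α-alkoxy ketone, or charge-transfer quenching of the excited carbonyl by the electron-rich arenes, may outrun hydrogen abstraction at C2, and closure of the biradical may place the C2 aryl group on the concave face in part. Fallback (sets out from 15 and bromide 4, returns at 17): ring A would be closed through the O3–C2 bond instead of the C1–C2 bond. Bromide 4 and PPh3 give the phosphonium salt F1. Deprotonation (NaN(SiMe3)2, THF, −78 °C) and Wittig olefination of 15 give the benzylidene oxolane F2. Upjohn dihydroxylation (OsO4 cat., N-methylmorpholine N-oxide) from the face anti to the C4 side chain gives the diol F3, with the C1 hydroxyl placed as in the target. BF3·OEt2 with EtSH at low temperature then ionises C2; the ether oxygen O3 captures the cation to form the five-membered ring with the aryl group exo, and the oxonium loses its arylmethyl group to the thiol, which gives 17.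

Step 8. What may go wrong: the aromatic, electron-rich aldehyde reacts slowly, so the transient allenylmetal may lose part of its axial chirality before addition, and the looser transition state may erode the anti selectivity. Fallback for the diastereoselectivity (sets out from the mixture of 13 and its C6 epimer, returns at 13): the mixture of 13 and the syn adduct F4 would be oxidised with Dess–Martin periodinane (NaHCO3 buffer) to the ynone F5, which keeps C5. Chelation-controlled reduction with Zn(BH4)2, through a six-membered chelate between the carbonyl oxygen and O3, then delivers hydride anti to the ethynyl group and returns 13. C6 is then set by substrate control and not by the propargylation.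

Step 9. What may go wrong: the ether oxygen O3 or the arenes may capture the gold carbene (oxonium ylide formation with benzyl transfer, or arene insertion) in competition with O–H insertion, and a second oxidation of the carbene by the N-oxide is possible. Fallback (sets out from 13, returns at 15): endo-cycloisomerisation of 13 through a molybdenum vinylidene (Mo(CO)6, Me3NO, Et3N, Et2O) gives the dihydrofuran F6. Hydroboration (BH3·THF, then NaBO3), with boron adding to C1 anti to the C5 substituent, gives the oxolan-3-ol F7, and Dess–Martin oxidation gives 15 without a carbene.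

## Further compounds

F1 | step 10 | ({4-[(tert-butyldimethylsilyl)oxy]-3-methoxyphenyl}methyl)triphenylphosphonium bromide | COc1cc(C[P+](c2ccccc2)(c2ccccc2)c2ccccc2)ccc1O[Si](C)(C)C(C)(C)C.[Br-]
F2 | step 10 | (2S,3R,4Z)-2-(3,4-dimethoxyphenyl)-4-({4-[(tert-butyldimethylsilyl)oxy]-3-methoxyphenyl}methylidene)-3-[({4-[(tert-butyldimethylsilyl)oxy]-3-methoxyphenyl}methoxy)methyl]oxolane | COc1cc(COC[C@@H]2[C@@H](c3ccc(OC)c(OC)c3)OC/C2=C\c2ccc(O[Si](C)(C)C(C)(C)C)c(OC)c2)ccc1O[Si](C)(C)C(C)(C)C
F3 | step 10 | (3S,4R,5S)-5-(3,4-dimethoxyphenyl)-3-[(R)-{4-[(tert-butyldimethylsilyl)oxy]-3-methoxyphenyl}(hydroxy)methyl]-4-[({4-[(tert-butyldimethylsilyl)oxy]-3-methoxyphenyl}methoxy)methyl]oxolan-3-ol | COc1cc(COC[C@@H]2[C@@H](c3ccc(OC)c(OC)c3)OC[C@]2(O)[C@H](O)c2ccc(O[Si](C)(C)C(C)(C)C)c(OC)c2)ccc1O[Si](C)(C)C(C)(C)C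
F4 | step 8 | (1R,2R)-1-(3,4-dimethoxyphenyl)-2-[({4-[(tert-butyldimethylsilyl)oxy]-3-methoxyphenyl}methoxy)methyl]but-3-yn-1-ol (syn adduct) | C#C[C@H](COCc1ccc(O[Si](C)(C)C(C)(C)C)c(OC)c1)[C@@H](O)c1ccc(OC)c(OC)c1
F5 | step 8 | (2R)-1-(3,4-dimethoxyphenyl)-2-[({4-[(tert-butyldimethylsilyl)oxy]-3-methoxyphenyl}methoxy)methyl]but-3-yn-1-one | C#C[C@H](COCc1ccc(O[Si](C)(C)C(C)(C)C)c(OC)c1)C(=O)c1ccc(OC)c(OC)c1
F6 | step 9 | (2S,3R)-2-(3,4-dimethoxyphenyl)-3-[({4-[(tert-butyldimethylsilyl)oxy]-3-methoxyphenyl}methoxy)methyl]-2,3-dihydrofuran | COc1cc(COC[C@H]2C=CO[C@@H]2c2ccc(OC)c(OC)c2)ccc1O[Si](C)(C)C(C)(C)C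
F7 | step 9 | (3S,4S,5S)-5-(3,4-dimethoxyphenyl)-4-[({4-[(tert-butyldimethylsilyl)oxy]-3-methoxyphenyl}methoxy)methyl]oxolan-3-ol | COc1cc(COC[C@@H]2[C@@H](c3ccc(OC)c(OC)c3)OC[C@H]2O)ccc1O[Si](C)(C)C(C)(C)C
A1 | alternative 1 | 1-(4-hydroxy-3-methoxyphenyl)-4-(3,4-dimethoxyphenyl)-2,3-bis(hydroxymethyl)butane-1,2,4-triol (pentaol, configuration drawn as in the target) | COc1cc([C@@H](O)[C@@](O)(CO)[C@H](CO)[C@H](O)c2ccc(OC)c(OC)c2)ccc1O
A2 | alternative 2 | 2-{4-[(tert-butyldimethylsilyl)oxy]-3-methoxyphenyl}-6-(3,4-dimethoxyphenyl)-3,7-dioxabicyclo[3.3.0]octan-8-one (ring configuration of the target, H at C1) | COc1cc([C@H]2OC[C@@H]3[C@@H](c4ccc(OC)c(OC)c4)OC(=O)[C@H]23)ccc1O[Si](C)(C)C(C)(C)C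
A3 | alternative 2 | 2-{4-[(tert-butyldimethylsilyl)oxy]-3-methoxyphenyl}-6-(3,4-dimethoxyphenyl)-1-hydroxy-3,7-dioxabicyclo[3.3.0]octan-8-one | COc1cc([C@H]2OC[C@@H]3[C@@H](c4ccc(OC)c(OC)c4)OC(=O)[C@]23O)ccc1O[Si](C)(C)C(C)(C)C
A4 | alternative 3 | (R)-1-{4-[(tert-butyldimethylsilyl)oxy]-3-methoxyphenyl}-1-{[(E)-3-(3,4-dimethoxyphenyl)prop-2-en-1-yl]oxy}-3-hydroxypropan-2-one | COc1cc([C@@H](OC/C=C/c2ccc(OC)c(OC)c2)C(=O)CO)ccc1O[Si](C)(C)C(C)(C)C
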